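**Retrosynthetic overview** (locants follow the benzofuran-2-one core: O1, C2, C3, C3a, C4–C7, C7a)
1. The palmitate ester leads back to (−)-loliolide. The butenolide comes from methyl addition to the C7a ketone of a (Z)-2-(6-oxocyclohexylidene)acetate, whose alkoxide closes O1–C2 and sets C7a.
2. The C3a=C3 bond comes from aldol addition and dehydration between ethyl glyoxylate and the enolate C7a(O⁻)=C3a.
3. That enolate, and with it the carbocycle C3a–C4–C5–C6–C7–C7a, comes from one-carbon ring enlargement of a (4S)-4-silyloxy-2,2-dimethylcyclopentanone (ring C4–C5–C6–C7–C7a); the CHBr carbenoid carbon becomes C3a.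
4. Enabling feature: C3a is the only ring carbon between the oxygen-bearing C7a (a latent ketone) and the quaternary C4. Removing it leaves a 2,2-dimethylcyclopentanone in which C4 is the better migrating group, and re-inserting it puts the enolate at the neopentyl position that deprotonation cannot reach.
5. Ring order: cyclopentane (bought), then cyclohexane (step 5), then butenolide (step 7). C6 comes from an asymmetric conjugate borylation and C7a from substrate control.

Key step: step 5

Assumption: the enantiomer of the Josiphos-type ligand used is the one that delivers boron to the enone face giving the (S)-boronate; both ligand enantiomers are sold.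

Step 1
Reactants: 1 2,2-dimethylcyclopentan-1-one
Product: 2 5,5-dimethylcyclopent-2-en-1-one
Conditions: IBX (2 equiv), DMSO/fluorobenzene, 75 °C
Reagents that add atoms: none
Why: IBX-mediated α,β-dehydrogenation of a ketone; only one α-carbon of 1 carries hydrogens, so a single enone can form and the quaternary carbon prevents a second dehydrogenation.

Step 2
Reactants: 2 5,5-dimethylcyclopent-2-en-1-one
Product: 4 (4S)-4-hydroxy-2,2-dimethylcyclopentan-1-one, via pinacol boronate 3 (not isolated)
Conditions: B2pin2, CuCl (cat.), NaOt-Bu (cat.), Josiphos-type bisphosphine (cat.), MeOH (2 equiv), THF, rt; then NaBO3·4H2O, THF/H2O, rt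
Reagents that add atoms: bis(pinacolato)diboron, CC1(C)OB(OC1(C)C)B1OC(C)(C)C(C)(C)O1 (its atoms stay only in 3); sodium perborate, [Na+].[O-]OB=O
Why: Copper(I)-catalysed enantioselective conjugate borylation followed by stereoretentive C–B oxidation; the chiral bisphosphine on the Cu–Bpin species selects the enone face and so sets C6 as S, and perborate is mild enough not to dehydrate the β-hydroxy ketone.

Step 3
Reactants: 4 (4S)-4-hydroxy-2,2-dimethylcyclopentan-1-one
Product: 5 (4S)-4-[(tert-butyldimethylsilyl)oxy]-2,2-dimethylcyclopentan-1-one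
Conditions: TBSCl, imidazole, DMF, 0 °C to rt
Reagents that add atoms: tert-butyldimethylsilyl chloride, CC(C)(C)[Si](C)(C)Cl
Why: Standard silylation under weakly basic conditions protects the alcohol for the organolithium steps without triggering β-elimination and leaves C6 untouched.

Step 4
Reactants: 5 (4S)-4-[(tert-butyldimethylsilyl)oxy]-2,2-dimethylcyclopentan-1-one
Product: 6 (4S)-4-[(tert-butyldimethylsilyl)oxy]-1-(dibromomethyl)-2,2-dimethylcyclopentan-1-ol (both C1 epimers)
Conditions: CH2Br2, LDA, THF, −90 °C; then 5, −90 °C; AcOH quench at −90 °C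
Reagents that add atoms: dibromomethane, BrCBr
Why: 1,2-Addition of dibromomethyllithium, preformed at a temperature where it persists, to the ketone; the small nucleophile reaches the neopentyl carbonyl carbon, and the new carbinol centre may form as a mixture because it becomes sp2 again in step 5.

Step 5
Reactants: 6 (4S)-4-[(tert-butyldimethylsilyl)oxy]-1-(dibromomethyl)-2,2-dimethylcyclopentan-1-ol; 7 ethyl glyoxylate (freshly cracked and distilled)
Product: 10 ethyl 2-[(4S)-4-[(tert-butyldimethylsilyl)oxy]-2,2-dimethyl-6-oxocyclohexyl]-2-hydroxyacetate (mixture at the two new centres), via lithium bromocarbenoid 8 (not isolated), via ring-enlarged lithium enolate 9 (not isolated)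
Conditions: n-BuLi (2.1 equiv), THF, −90 °C to −20 °C; recool to −78 °C, 7; AcOH quench at −78 °C
Reagents that add atoms: none
Why: The first equivalent of n-BuLi deprotonates the carbinol and the second exchanges one bromine to give the β-oxido bromocarbenoid 8; on warming, loss of LiBr from its electrophilic carbenoid carbon (the future C3a) is concerted with the alkoxide-driven 1,2-shift of a ring carbon from the carbinol carbon (C7a) to that carbon, which turns the cyclopentane into the cyclohexane ring and delivers it as lithium enolate 9 with its C=C exactly between C7a and the inserted C3a. The closest known reaction type is the β-oxido carbenoid one-carbon ring enlargement of cycloalkanones through their dihalomethyllithium adducts, with capture of the regiodefined enolate by an electrophile. No ring is closed by cyclisation: the six-membered ring arises by insertion of one carbon into the C7a–C4 bond of the five-membered ring, and the butenolide follows in step 7. The selectivity needed is migration of the quaternary C4 and not of the C7 methylene; the substrate secures it because the more substituted, more electron-rich carbon migrates to an electron-poor carbenoid centre and because the shift relieves the crowding between the carbinol carbon and the adjacent gem-dimethyl carbon, and both epimers of 6 converge since C7a becomes sp2. Enolate 9 could not be made from the six-membered ketone by deprotonation (base would take a C7 proton and invite loss of silanolate), so it is used at once at −78 °C in an aldol addition to the unhindered, highly electrophilic aldehyde 7, which forges the C3a–C3 bond next to the quaternary carbon and brings in C2. The two new stereocentres (C3a and C3) are not controlled and need not be, since both become sp2 in step 6, and C6 is not touched.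

Step 6
Reactants: 10 ethyl 2-[(4S)-4-[(tert-butyldimethylsilyl)oxy]-2,2-dimethyl-6-oxocyclohexyl]-2-hydroxyacetate
Product: 12 ethyl (2Z)-2-[(4S)-4-[(tert-butyldimethylsilyl)oxy]-2,2-dimethyl-6-oxocyclohexylidene]acetate, via mesylate 11 (not isolated)
Conditions: MsCl, Et3N (3.5 equiv), CH2Cl2, −20 °C to rt
Reagents that add atoms: methanesulfonyl chloride, CS(=O)(=O)Cl (its atoms stay only in 11)
Why: Mesylation of the aldol hydroxyl and E1cB elimination through the acidic C3a–H complete an aldol condensation; the ester should end up on the ketone side (Z) because the other geometry presses it against the gem-dimethyl group (A1,3 strain), and the weak amine base spares the β-silyloxy ketone.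

Step 7
Reactants: 12 ethyl (2Z)-2-[(4S)-4-[(tert-butyldimethylsilyl)oxy]-2,2-dimethyl-6-oxocyclohexylidene]acetate
Product: 14 (6S,7aR)-6-[(tert-butyldimethylsilyl)oxy]-4,4,7a-trimethyl-5,6,7,7a-tetrahydro-1-benzofuran-2(4H)-one, via cerium alkoxide 13 (not isolated)
Conditions: MeLi, anhydrous CeCl3, THF, −78 °C to 0 °C; aqueous work-up
Reagents that add atoms: methyllithium, [Li]C; cerium(III) chloride, Cl[Ce](Cl)Cl (its atoms stay only in 13)
Why: Non-basic organocerium 1,2-addition to the ketone is followed by lactonisation of the alkoxide onto the cis ester; the ring is locked with the silyloxy group equatorial, so one C4 methyl is axial and blocks the axial trajectory at C7a, and methyl therefore enters equatorially, cis to the C6 oxygen, which places O1 trans to it and sets C7a as R.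

Step 8
Reactants: 14 (6S,7aR)-6-[(tert-butyldimethylsilyl)oxy]-4,4,7a-trimethyl-5,6,7,7a-tetrahydro-1-benzofuran-2(4H)-one
Product: 15 (−)-loliolide, (6S,7aR)-6-hydroxy-4,4,7a-trimethyl-5,6,7,7a-tetrahydro-1-benzofuran-2(4H)-one
Conditions: HF·pyridine, THF, 0 °C to rt
Reagents that add atoms: none
Why: Fluoride cleavage of the silyl ether under slightly acidic conditions leaves the butenolide and the tertiary allylic C7a–O bond intact and touches no stereocentre.

Step 9
Reactants: 15 (−)-loliolide; 16 palmitoyl chloride
Product: 17 (−)-3-O-palmitoylloliolide, (6S,7aR)-4,4,7a-trimethyl-2-oxo-2,4,5,6,7,7a-hexahydro-1-benzofuran-6-yl hexadecanoate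
Conditions: Et3N, DMAP (cat.), CH2Cl2, 0 °C to rt
Reagents that add atoms: none
Why: DMAP-catalysed acylation of the hindered axial secondary alcohol by the acid chloride does not break the C6–O bond, so the configuration is retained.

**Compound list**
1 | 2,2-dimethylcyclopentan-1-one | CC1(C)CCCC1=O | starting material
2 | 5,5-dimethylcyclopent-2-en-1-one | CC1(C)CC=CC1=O | intermediate
3 | (4S)-2,2-dimethyl-4-(4,4,5,5-tetramethyl-1,3,2-dioxaborolan-2-yl)cyclopentan-1-one | CC1(C)OB(OC1(C)C)[C@H]1CC(C)(C)C(=O)C1 | intermediate
4 | (4S)-4-hydroxy-2,2-dimethylcyclopentan-1-one | O[C@H]1CC(C)(C)C(=O)C1 | intermediate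
5 | (4S)-4-[(tert-butyldimethylsilyl)oxy]-2,2-dimethylcyclopentan-1-one | CC(C)(C)[Si](C)(C)O[C@H]1CC(C)(C)C(=O)C1 | intermediate
6 | (4S)-4-[(tert-butyldimethylsilyl)oxy]-1-(dibromomethyl)-2,2-dimethylcyclopentan-1-ol, both C1 epimers | CC(C)(C)[Si](C)(C)O[C@H]1CC(C)(C)C(O)(C(Br)Br)C1 | intermediate
7 | ethyl glyoxylate | CCOC(=O)C=O | starting material
8 | lithium (4S)-1-[bromo(lithio)methyl]-4-[(tert-butyldimethylsilyl)oxy]-2,2-dimethylcyclopentan-1-olate | CC(C)(C)[Si](C)(C)O[C@H]1CC(C)(C)C(O[Li])(C([Li])Br)C1 | intermediate
9 | lithium (5S)-5-[(tert-butyldimethylsilyl)oxy]-3,3-dimethylcyclohex-1-en-1-olate | CC(C)(C)[Si](C)(C)O[C@H]1CC(C)(C)C=C(O[Li])C1 | intermediate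
10 | ethyl 2-[(4S)-4-[(tert-butyldimethylsilyl)oxy]-2,2-dimethyl-6-oxocyclohexyl]-2-hydroxyacetate, mixture at ring C1 and at the carbinol carbon | CC(C)(C)[Si](C)(C)O[C@H]1CC(C)(C)C(C(O)C(=O)OCC)C(=O)C1 | intermediate
11 | ethyl 2-[(4S)-4-[(tert-butyldimethylsilyl)oxy]-2,2-dimethyl-6-oxocyclohexyl]-2-(methanesulfonyloxy)acetate | CC(C)(C)[Si](C)(C)O[C@H]1CC(C)(C)C(C(OS(C)(=O)=O)C(=O)OCC)C(=O)C1 | intermediate
12 | ethyl (2Z)-2-[(4S)-4-[(tert-butyldimethylsilyl)oxy]-2,2-dimethyl-6-oxocyclohexylidene]acetate | CC(C)(C)[Si](C)(C)O[C@H]1CC(C)(C)/C(=C/C(=O)OCC)C(=O)C1 | intermediate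
13 | dichlorocerium alkoxide of ethyl (2Z)-2-[(2R,4S)-4-[(tert-butyldimethylsilyl)oxy]-2-hydroxy-2,6,6-trimethylcyclohexylidene]acetate | CC(C)(C)[Si](C)(C)O[C@H]1CC(C)(C)/C(=C/C(=O)OCC)[C@](C)(O[Ce](Cl)Cl)C1 | intermediate
14 | (6S,7aR)-6-[(tert-butyldimethylsilyl)oxy]-4,4,7a-trimethyl-5,6,7,7a-tetrahydro-1-benzofuran-2(4H)-one | CC(C)(C)[Si](C)(C)O[C@H]1CC(C)(C)C2=CC(=O)O[C@]2(C)C1 | intermediate
15 | (−)-loliolide | O[C@H]1CC(C)(C)C2=CC(=O)O[C@]2(C)C1 | intermediate
16 | palmitoyl chloride | CCCCCCCCCCCCCCCC(=O)Cl | starting material
17 | (−)-3-O-palmitoylloliolide | CCCCCCCCCCCCCCCC(=O)O[C@H]1CC(C)(C)C2=CC(=O)O[C@]2(C)C1 | target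

Total step count: 9. Longest linear sequence: 9 (1 to 17).

**Steps most likely to fail**

1. **Step 5.** The ring methylene may migrate instead of the quaternary carbon. The carbenoid may be protonated or decompose before the shift, or aldol capture at the neopentyl enolate carbon may be too slow.
 - The fallback sets out from 5 and enlarges the same ring by an α-ketol rearrangement, in which the ketone carbon of 5 becomes C3a.
 - 1-Ethoxyvinyllithium adds to 5 to give the enol ether carbinol F1. Dilute oxalic acid hydrolyses it to the tertiary ketol 1-acetylcyclopentanol F2.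
 - Catalytic KOt-Bu in t-BuOH equilibrates F2 by shift of the ring methylene to the acetyl carbon, as in base-induced D-homoannulation of 17-hydroxy-20-oxo steroids. This gives the non-enolisable hydroxy ketone F3, which should be favoured because its methyl and silyloxy groups are both equatorial.
 - Lithium ethoxyacetylide adds to F3 to give the diol F4. Dilute H2SO4 in THF then brings about Meyer–Schuster rearrangement, lactonisation and desilylation.
 - The fallback rejoins the route at 15.

2. **Step 4.** The basic and thermally fragile dibromomethyllithium may enolise the hindered ketone or decompose before it adds.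
 - The fallback sets out from 5 and uses a sulfoxide-stabilised carbenoid precursor.
 - The lithium anion of chloromethyl p-tolyl sulfoxide, stable at −78 °C, adds to 5 to give the chloro sulfoxide carbinol F5.
 - Deprotonation with LDA and sulfoxide–lithium exchange with t-BuLi give the lithium chlorocarbenoid F6, which loses LiCl with the same 1,2-shift.
 - The fallback rejoins the route at enolate 9.

3. **Step 7.** Methyl may add in conjugate fashion to the doubly activated alkene, or enolisation towards C7 may lead to loss of silanolate.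
 - The fallback sets out from 12 and masks the acceptor.
 - Thiophenol with catalytic Et3N adds at C3 to give the sulfide keto ester F7.
 - The methylcerium reagent then adds to the ketone under the same conformational control, and the alkoxide lactonises to the saturated phenylthio lactone F8.
 - mCPBA gives the sulfoxide F9, and warming in toluene causes syn-elimination towards the C3a hydrogen.
 - The fallback rejoins the route at 14.

**Further compounds**
F1 | step 5 | (4S)-4-[(tert-butyldimethylsilyl)oxy]-1-(1-ethoxyethenyl)-2,2-dimethylcyclopentan-1-ol | CC(C)(C)[Si](C)(C)O[C@H]1CC(C)(C)C(O)(C(=C)OCC)C1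
F2 | step 5 | 1-[(4S)-4-[(tert-butyldimethylsilyl)oxy]-1-hydroxy-2,2-dimethylcyclopentyl]ethan-1-one | CC(C)(C)[Si](C)(C)O[C@H]1CC(C)(C)C(O)(C(C)=O)C1
F3 | step 5 | (2R,4S)-4-[(tert-butyldimethylsilyl)oxy]-2-hydroxy-2,6,6-trimethylcyclohexan-1-one | CC(C)(C)[Si](C)(C)O[C@H]1CC(C)(C)C(=O)[C@](C)(O)C1
F4 | step 5 | (2R,4S)-4-[(tert-butyldimethylsilyl)oxy]-1-(ethoxyethynyl)-2,6,6-trimethylcyclohexane-1,2-diol | CC(C)(C)[Si](C)(C)O[C@H]1CC(C)(C)C(O)(C#COCC)[C@](C)(O)C1
F5 | step 4 | (4S)-4-[(tert-butyldimethylsilyl)oxy]-1-[chloro(4-methylbenzenesulfinyl)methyl]-2,2-dimethylcyclopentan-1-ol | CC(C)(C)[Si](C)(C)O[C@H]1CC(C)(C)C(O)(C(Cl)S(=O)c2ccc(C)cc2)C1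
F6 | step 4 | lithium (4S)-4-[(tert-butyldimethylsilyl)oxy]-1-[chloro(lithio)methyl]-2,2-dimethylcyclopentan-1-olate | CC(C)(C)[Si](C)(C)O[C@H]1CC(C)(C)C(O[Li])(C([Li])Cl)C1
F7 | step 7 | ethyl 2-[(4S)-4-[(tert-butyldimethylsilyl)oxy]-2,2-dimethyl-6-oxocyclohexyl]-2-(phenylsulfanyl)acetate | CC(C)(C)[Si](C)(C)O[C@H]1CC(C)(C)C(C(Sc2ccccc2)C(=O)OCC)C(=O)C1
F8 | step 7 | (6S,7aR)-6-[(tert-butyldimethylsilyl)oxy]-4,4,7a-trimethyl-3-(phenylsulfanyl)hexahydro-1-benzofuran-2(3H)-one | CC(C)(C)[Si](C)(C)O[C@H]1CC(C)(C)C2C(Sc3ccccc3)C(=O)O[C@]2(C)C1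
F9 | step 7 | (6S,7aR)-3-(benzenesulfinyl)-6-[(tert-butyldimethylsilyl)oxy]-4,4,7a-trimethylhexahydro-1-benzofuran-2(3H)-one | CC(C)(C)[Si](C)(C)O[C@H]1CC(C)(C)C2C(S(=O)c3ccccc3)C(=O)O[C@]2(C)C1
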